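Early on, dissolved starting material has to build up from none before product can follow it, so I begin by asking how long material queues on its way to product.

    starting material + free catalyst ⇌ free catalyst + intermediate (K1 = 0.433, k1 = 226 /M/min)
    reagent + second catalyst + intermediate → second catalyst + product (k2 = 0.821 /M²/min)
    solid substrate ⇌ starting material, rate k3*(cs3 - [starting material]) while solid is left; crystals form when [starting material] > cs3 (cs3 = 0.088 M, k3 = 0.0438 /min)

solid substrate 0.50 M; reagent 0.800 equiv; free catalyst 0.05 mol%; second catalyst 14 mol%; time 12 h

- which holds at 12 h: what has brought the reaction to rest, or that it has not come to rest (for what has run out or reacted, a solid counts together with what of it has only dissolved) (no working catalyst is left / the reagent has run out first / forward and back rates have come level / all of the solid substrate has reacted / it is still moving)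
- part of the solid substrate that has turned into other species by 12 h (what has only dissolved does not count)
- how much product there is at 12 h, in percent of the solid substrate charged
- how much starting material there is at 12 h, in percent of the solid substrate charged

- given per volume of solution although it is solid: solid substrate
- at the start none of the solid substrate is in solution
- what has only dissolved of solid substrate counts as not reacted
- the reaction counts as stopped when no species that holds the solid substrate changes by six tenths of a point or more over the second half of the time
- starting material means what is dissolved; the solid is not counted in it
- run time (flask): 12 h

**The queue.** While solid lasts, one flow passes through steps in series, and each step costs a wait: 22.8 min for dissolution, 17.7 min for the catalysed step, and 100 min for the reagent step at full charge, a wait that grows as the inverse of the reagent left. Their sum is the queue time 141 min, and the solubility divided by it gives the flow. The first two waits make 40.5 min, so the reagent step, slower than both together, is the rate-limiting step, and reagent, the limiting reagent, caps product at 80.0%.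

**The curve.** I reckon that product lags by about 40.5 min, short against the run, and then climbs at 0.0749 /h as a fraction of the charge, while starting material stands at 14.8% of the charge. I see no sharp knee, since the slope eases as reagent falls. Summing the waits over the reagent used, with 4.55 solubilities of reagent charged, reagent is down to 50.0% at 7.49 h, with product at 40.0%, and down to 25.0% at 13.5 h, with product at 60.0%.

**My figures.** Stepping back from there at that moment's slope, I get product 56.3% at 12 h. The queue then stands at 380 min, which gives starting material 16.5%, intermediate 6.81% and solid 20.4%. With solid and reagent both present, the flask is moving, and conversion is 63.1%.

**The forecast.** It says it is still moving, with conversion 63.5%, product 57% and starting material 16.4%, on the ground that “The solid keeps the solution close to saturation”. Its product is above mine.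

**The simulation.** It gives it is still moving, with conversion 63.0%, product 56.2% and starting material 16.5%.

**Queue tested.** With 30% of the reagent left at 12.0 h, the reagent wait in this flask is 338 min, longer than the 40.5 min of the other steps together, and the queue time puts starting material at 16.5% of the charge against 16.5% simulated. In the neighbour flask, with 24 mol% of second catalyst and 14% of reagent left at 12.0 h, the reagent wait is 419 min, and the queue time puts starting material at 16.7% against 16.6% simulated.

The numbers are assumed; the result is computed.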